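Target: (1R,3S)-1,3-bis(2,4,5-trimethoxyphenyl)butan-1-ol, read as ring A–C1H(OH)–C2H2–C3H(C4H3)–ring B. Apart from the two arenes it is acyclic, so no ring has to be built.
Enabling feature: C2 is a bare methylene between the ring A carbinol carbon C1 and the methyl-bearing ring B methine C3. C1 therefore maps onto an aryl aldehyde carbon, and C2 onto the α-carbon of a 3-arylbutanoic acid that gives up its carboxyl carbon as CO2.
Retrosynthetic cuts, in order: the O–Si bond of a C1 silyl ether; C1–C2 (key step); the acyl–O bonds of the N-(acyloxy)phthalimide and of the ethyl ester behind it; the C3–H bond (back to an E enoate); C2=C3 (back to an aryl methyl ketone and a phosphonoacetate).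
Forward order: C2=C3 olefination, C3–H installation, exchange of ester for active ester, C1–C2 coupling with 2,4,5-trimethoxybenzaldehyde, desilylation.
Stereochemistry: 3S comes from ligand-controlled copper hydride delivery to the Re face of C3 of the E enoate. 1R comes from a chiral sulfonamide–oxazoline chromium complex that steers C2 onto the Re face of the aldehyde.

Key step: step 5

Assumption: the antipodes named for the two chiral ligands ((S)-DTBM-SEGPHOS in step 2, (R)-SulfOx in step 5) follow quadrant-model analogies with β-methylcinnamates and with aryl aldehydes; both ligands can be had in either form, so a reversed sense of induction would be met by exchanging the antipode and nothing else.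
(R)-SulfOx = N-[2-[(4R)-4-tert-butyl-4,5-dihydro-1,3-oxazol-2-yl]-6-methylphenyl]methanesulfonamide, CC(C)(C)[C@@H]1COC(=N1)c1cccc(C)c1NS(C)(=O)=O. It belongs to a ligand class known from asymmetric chromium-mediated carbonyl additions.

Step 1
Reactants: 1 2,4,5-trimethoxyacetophenone; 2 triethyl phosphonoacetate
Product: 4 ethyl (E)-3-(2,4,5-trimethoxyphenyl)but-2-enoate, via sodium phosphonate carbanion 3 (not isolated)
Conditions: 2 (2 equiv), NaH (2 equiv), THF, 0 °C to rt; then 1, reflux; dilute aq. HCl quench; E isomer separated from Z on silica
Reagents that add atoms: none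
Why: Horner–Wadsworth–Emmons olefination, in which the preformed carbanion 3 adds reversibly to the aryl methyl ketone and phosphate elimination through the less congested oxaphosphetane favours the E enoate (aryl trans to ester), as is well known for ortho-alkoxy acetophenones, while the minor Z isomer is removed because it would give the opposite C3 configuration in step 2.

Step 2
Reactants: 4 ethyl (E)-3-(2,4,5-trimethoxyphenyl)but-2-enoate
Product: 5 ethyl (S)-3-(2,4,5-trimethoxyphenyl)butanoate
Conditions: Cu(OAc)2·H2O (3 mol %), (S)-DTBM-SEGPHOS (3.3 mol %), (EtO)2MeSiH (2 equiv), t-BuOH (2 equiv), toluene, 0 °C to rt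
Reagents that add atoms: none
Why: Copper hydride catalysed asymmetric conjugate reduction (1,4-hydrosilylation) of a β-aryl-β-methyl enoate, in which the bisphosphine-bound copper hydride delivers hydride to the Re face of C3 of the geometrically pure E olefin and so sets 3S, t-BuOH turns the catalyst over, and the ester and aryl ethers are inert.

Step 3
Reactants: 5 ethyl (S)-3-(2,4,5-trimethoxyphenyl)butanoate
Product: 7 (S)-3-(2,4,5-trimethoxyphenyl)butanoic acid, via lithium carboxylate 6 (not isolated)
Conditions: LiOH·H2O (3 equiv), THF–MeOH–H2O, rt; then dilute aq. HCl to pH 2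
Reagents that add atoms: lithium hydroxide (hydroxide oxygen), [Li+].[OH-]
Why: Saponification of an unhindered ethyl ester, which cannot touch C3 because that centre is β to the carbonyl group and carries no acidic hydrogen.

Step 4
Reactants: 7 (S)-3-(2,4,5-trimethoxyphenyl)butanoic acid; 8 N-hydroxyphthalimide
Product: 10 1,3-dioxoisoindolin-2-yl (S)-3-(2,4,5-trimethoxyphenyl)butanoate, via O-acylisourea 9 (not isolated)
Conditions: N,N'-diisopropylcarbodiimide (1.1 equiv), 4-(dimethylamino)pyridine (10 mol %), CH2Cl2, 0 °C to rt
Reagents that add atoms: none
Why: Steglich-type carbodiimide esterification through 9 with 4-(dimethylamino)pyridine as acyl-transfer catalyst, the standard entry to N-(acyloxy)phthalimide redox-active esters, which leaves C3 untouched.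

Step 5
Reactants: 10 1,3-dioxoisoindolin-2-yl (S)-3-(2,4,5-trimethoxyphenyl)butanoate; 11 2,4,5-trimethoxybenzaldehyde
Product: 14 [(1R,3S)-1,3-bis(2,4,5-trimethoxyphenyl)butoxy]trimethylsilane, via alkylchromium 12 (not isolated), via chromium alkoxide 13 (not isolated)
Conditions: CrCl2 (20 mol %), (R)-SulfOx (24 mol %), Et3N (24 mol %), MeCN, rt, 1 h; then 11 (2 equiv), Me3SiCl (2.5 equiv), 2,6-lutidine (1 equiv), n-Bu4NPF6 (0.1 mol/L), MeCN, 0 °C to rt, divided cell (glass frit), nickel foam cathode held at the trivalent/divalent chromium wave, Al anode in n-Bu4NCl/MeCN, 10 added over 4 h, about 2.2 F per mol of 10; aq. NaHCO3, Et3N-washed silica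
Reagents that add atoms: chlorotrimethylsilane, C[Si](C)(C)Cl
Why: Proposed new method: the cathode reduces trivalent chromium to the (R)-SulfOx-bound divalent state, which passes one electron to the Me3SiCl-activated imide of 10, so that N–O cleavage and loss of CO2 leave a primary radical at C2 that a second divalent chromium traps as alkylchromium 12; 12 adds to the chromium-bound carbonyl group of 11 to give alkoxide 13, and Me3SiCl silylates 13, releasing 14 and trivalent chromium for the next cathodic turnover. The closest known reaction types are the racemic decarboxylative Nozaki–Hiyama–Kishi-type alkylation of aldehydes by redox-active esters with stoichiometric CrCl2, the electrochemically driven catalytic asymmetric Nozaki–Hiyama–Kishi coupling of alkenyl halides, and the cobalt/chromium asymmetric alkylation of aldehydes with sulfonamide–oxazoline ligands; their merger into a cathodic, enantioselective, decarboxylative alkyl transfer has not been shown. One skeletal bond (C1–C2) forms and no ring closes. The only new stereocentre, C1, is controlled by the ligand: in the octahedral trivalent complex the alkyl group and the aldehyde sit cis, the tert-butyl oxazoline and the sulfonyl group block the Si face, and attack of C2 on the Re face gives 1R, while the C3 centre, 1,3-remote and located on the nucleophile, should add little bias, so that any 1S product is a diastereomer removable by chromatography. Chemoselectivity rests on chromium capture of the C2 radical outrunning the neophyl-type 1,2-shift of ring B, 1,6-hydrogen transfer from its ortho methoxy group and hydrogen abstraction from solvent, which is secured by a standing pool of divalent chromium (CrCl2 charged as such, slow addition of 10), because capture is bimolecular and fast whereas the shift of an unstrained β-aryl radical is slow; C3 never becomes a radical centre and stays S. The three donor methoxy groups of 11 move its own reduction far negative of the chromium couple, which holds back ketyl and pinacol formation; the working potential also lies positive of the direct reduction of 10, the sacrificial anode spares both easily oxidised arenes, and the divided cell together with 2,6-lutidine keeps aluminium cations and HCl away from the ionisable benzylic silyl ether.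

Step 6
Reactants: 14 [(1R,3S)-1,3-bis(2,4,5-trimethoxyphenyl)butoxy]trimethylsilane
Product: 15 (1R,3S)-1,3-bis(2,4,5-trimethoxyphenyl)butan-1-ol
Conditions: K2CO3 (0.2 equiv), MeOH, 0 °C; chromatography on Et3N-washed silica (removal of any C1 epimer)
Reagents that add atoms: none
Why: Base-catalysed methanolysis of a trimethylsilyl ether, which takes place at silicon, so the C1–O bond is never broken and the acid-labile, strongly donor-substituted benzylic centre keeps its 1R configuration.

Compound list
1 | 2,4,5-trimethoxyacetophenone | COc1cc(OC)c(C(C)=O)cc1OC | starting material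
2 | triethyl phosphonoacetate | CCOC(=O)CP(=O)(OCC)OCC | starting material
3 | sodium salt of the triethyl phosphonoacetate carbanion (not isolated) | CCOC(=O)[CH-]P(=O)(OCC)OCC.[Na+] | intermediate
4 | ethyl (E)-3-(2,4,5-trimethoxyphenyl)but-2-enoate | CCOC(=O)/C=C(\C)c1cc(OC)c(OC)cc1OC | intermediate
5 | ethyl (S)-3-(2,4,5-trimethoxyphenyl)butanoate | CCOC(=O)C[C@H](C)c1cc(OC)c(OC)cc1OC | intermediate
6 | lithium (S)-3-(2,4,5-trimethoxyphenyl)butanoate (not isolated) | [Li+].[O-]C(=O)C[C@H](C)c1cc(OC)c(OC)cc1OC | intermediate
7 | (S)-3-(2,4,5-trimethoxyphenyl)butanoic acid | OC(=O)C[C@H](C)c1cc(OC)c(OC)cc1OC | intermediate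
8 | N-hydroxyphthalimide | O=C1c2ccccc2C(=O)N1O | starting material
9 | O-[(S)-3-(2,4,5-trimethoxyphenyl)butanoyl]-N,N'-diisopropylisourea (not isolated) | CC(C)NC(=NC(C)C)OC(=O)C[C@H](C)c1cc(OC)c(OC)cc1OC | intermediate
10 | 1,3-dioxoisoindolin-2-yl (S)-3-(2,4,5-trimethoxyphenyl)butanoate (N-hydroxyphthalimide ester of 7) | C[C@@H](CC(=O)ON1C(=O)c2ccccc2C1=O)c1cc(OC)c(OC)cc1OC | intermediate
11 | 2,4,5-trimethoxybenzaldehyde | COc1cc(OC)c(C=O)cc1OC | starting material
12 | dichloro[(2R)-2-(2,4,5-trimethoxyphenyl)propyl]chromium, trivalent, the chlorides standing in for deprotonated (R)-SulfOx, chloride and solvent; spatial arrangement at C3 as in 10, the descriptor changing only because CH2–Cr outranks aryl (not isolated) | C[C@@H](C[Cr](Cl)Cl)c1cc(OC)c(OC)cc1OC | intermediate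
13 | dichlorochromium (1R,3S)-1,3-bis(2,4,5-trimethoxyphenyl)butan-1-olate, trivalent, ancillary ligands simplified as in 12 (not isolated) | COc1cc(OC)c([C@H](O[Cr](Cl)Cl)C[C@H](C)c2cc(OC)c(OC)cc2OC)cc1OC | intermediate
14 | [(1R,3S)-1,3-bis(2,4,5-trimethoxyphenyl)butoxy]trimethylsilane | COc1cc(OC)c([C@H](O[Si](C)(C)C)C[C@H](C)c2cc(OC)c(OC)cc2OC)cc1OC | intermediate
15 | (1R,3S)-1,3-bis(2,4,5-trimethoxyphenyl)butan-1-ol | COc1cc(OC)c([C@H](O)C[C@H](C)c2cc(OC)c(OC)cc2OC)cc1OC | target

Total step count: 6. Longest linear sequence: 6 (1 to 15).

Steps most likely to fail

Step 5.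
- Risks: electron transfer from the ligated divalent chromium to the active ester may be slow. The C2 radical may abstract hydrogen or undergo aryl migration before capture. The aldehyde may be drawn into pinacol-type reduction. Facial control at C1 may be weak. The benzylic silyl ether may ionise under Lewis acidic conditions.
- Fallback: it uses known chemistry, sets out from acid 7 and comes back at target 15. It keeps the carboxyl carbon as C1 and forms the C1–ring A bond instead. Acid 7 is coupled with MeNH(OMe)·HCl (EDC·HCl, i-Pr2NEt, CH2Cl2) to (S)-N-methoxy-N-methyl-3-(2,4,5-trimethoxyphenyl)butanamide F1. Commercial 1-bromo-2,4,5-trimethoxybenzene is exchanged with n-BuLi in THF at −78 °C to 2,4,5-trimethoxyphenyllithium F2. F2 adds once to F1 (Weinreb ketone synthesis, aq. NH4Cl quench) to give (S)-1,3-bis(2,4,5-trimethoxyphenyl)butan-1-one F3. Corey–Bakshi–Shibata reduction of F3 follows, with BH3·SMe2 and (S)-tetrahydro-1-methyl-3,3-diphenyl-1H,3H-pyrrolo[1,2-c][1,3,2]oxazaborole in THF at −20 °C. Ring A acts as the large substituent, so this should give the 1R alcohol 15. Any 1S epimer is a separable diastereomer.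

Step 2.
- Risks: hydride transfer may be sluggish because three donor methoxy groups lower the electrophilicity of C3. The ortho methoxy group also twists ring B out of conjugation, which may blur the distinction between aryl and methyl in the catalyst pocket and lead to poor facial selectivity.
- Fallback: it sets out from enoate 4 and comes back at acid 7, replacing asymmetric catalysis by a hydrolytic kinetic resolution. Enoate 4 is hydrogenated (H2, Pd on carbon, EtOAc) to ethyl (±)-3-(2,4,5-trimethoxyphenyl)butanoate F4. F4 is then stirred with Burkholderia cepacia lipase in pH 7 phosphate buffer/MTBE to about half conversion. This enzyme class is known to hydrolyse the S enantiomer of ethyl 3-arylbutanoates preferentially. Acid 7 is taken into aqueous base, and unreacted ethyl (R)-3-(2,4,5-trimethoxyphenyl)butanoate F5 stays in the organic phase.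

Step 1.
- Risks: addition of the stabilised carbanion to a deactivated, ortho-substituted ketone may be slow, enolisation may compete, and E/Z control may be poor.
- Fallback: it sets out from ketone 1 and comes back at enoate 4, splitting the olefination into addition and elimination. Ethyl bromoacetate and activated Zn dust in THF give ethyl (bromozincio)acetate F6. F6 adds to 1, aided by chelation to the ortho methoxy group (Reformatsky reaction), to give ethyl (±)-3-hydroxy-3-(2,4,5-trimethoxyphenyl)butanoate F7. Dehydration with catalytic p-toluenesulfonic acid in warm toluene proceeds through the strongly stabilised benzylic cation. A DBU equilibration of any deconjugated olefin then follows, which should funnel the material to the thermodynamically preferred conjugated E isomer 4.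

Further compounds
F1 | step 5 | (S)-N-methoxy-N-methyl-3-(2,4,5-trimethoxyphenyl)butanamide | CON(C)C(=O)C[C@H](C)c1cc(OC)c(OC)cc1OC
F2 | step 5 | 2,4,5-trimethoxyphenyllithium | [Li]c1cc(OC)c(OC)cc1OC
F3 | step 5 | (S)-1,3-bis(2,4,5-trimethoxyphenyl)butan-1-one | COc1cc(OC)c(C(=O)C[C@H](C)c2cc(OC)c(OC)cc2OC)cc1OC
F4 | step 2 | ethyl (±)-3-(2,4,5-trimethoxyphenyl)butanoate | CCOC(=O)CC(C)c1cc(OC)c(OC)cc1OC
F5 | step 2 | ethyl (R)-3-(2,4,5-trimethoxyphenyl)butanoate | CCOC(=O)C[C@@H](C)c1cc(OC)c(OC)cc1OC
F6 | step 1 | ethyl (bromozincio)acetate | CCOC(=O)C[Zn]Br
F7 | step 1 | ethyl (±)-3-hydroxy-3-(2,4,5-trimethoxyphenyl)butanoate | CCOC(=O)CC(C)(O)c1cc(OC)c(OC)cc1OC
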